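**Plan**

- Retrosynthesis: the O1–isovaleroyl and O7–coumaroyl ester bonds are cut first, then C4–C11 (formylation of the ring enol ether), C8–C10 (hydroxymethyl anion on a C8 ketone), the ring bond C5–C6 (Nazarov closure), and finally C8–C7 and C9–C8 (vinyllithium addition, glycal formylation), back to L-arabinal.
- Enabling feature (iridoid numbering; β is the face of H5 and H9): C6–C7–C8–C9–C5 is a cross-conjugated dienone with the carbonyl at C8 and an oxygen on C7, and its C9=C5 alkene lies in a pentose-sized pyran (C1, O2, C3, C4, C5, C9).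
- Forward order: the pyran comes from L-arabinal; C8, C7 and C6 are hung on C9 as a 2-methoxyacryloyl group; the cyclopentenone closes by C5–C6 bond formation; C10, the C7 carbinol, the C3=C4 enol ether with C11 and the two esters follow.
- Stereochemistry: the C4 ether of L-arabinose steers C6 to the opposite face of C5; C9 follows by protonation to the cis fusion; C10 enters C8 on the convex face; hydride reaches C7 from O8–H; C1 is set last by acylation of the lactol.
- The C4 stereocentre is finally spent as the leaving group that creates C3=C4.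

Key step: step 7

Remarks: bicyclic compounds are named with iridoid numbering; NAP = 2-naphthylmethyl, TIPS = triisopropylsilyl, TES = triethylsilyl. Assumption: the methyl acetal is carried as the anomer with OMe trans to the C4 ether (1α), not the cis anomer; this centre is erased at lactol 27, so the other anomer would converge there. Carbinol 9 is a mixture at C8, which step 6 removes.

**Route**

Step 1
Reactants: 1 3,4-di-O-acetyl-L-arabinal
Product: 2 L-arabinal
Conditions: NaOMe (0.1 equiv), MeOH, rt
Reagents that add atoms: none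
Why: Zemplén transesterification removes both acetates as methyl acetate and leaves the glycal and its two stereocentres untouched.

Step 2
Reactants: 2 L-arabinal
Product: 3 3,4-di-O-(2-naphthylmethyl)-L-arabinal
Conditions: NaH, 2-(bromomethyl)naphthalene, Bu4NI (cat.), DMF, 0 °C → rt
Reagents that add atoms: 2-(bromomethyl)naphthalene, BrCc1ccc2ccccc2c1
Why: Williamson etherification of both alkoxides gives ethers that behave like benzyl ethers toward bases and Lewis acids but can later be removed with DDQ, so that no hydrogenation is needed once the cinnamate is in place.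

Step 3
Reactants: 3 3,4-di-O-(2-naphthylmethyl)-L-arabinal
Product: 5 2-C-formyl-3,4-di-O-(2-naphthylmethyl)-L-arabinal, via iminium salt 4 (not isolated)
Conditions: POCl3, DMF, 0 °C → rt; then aq NaOAc
Reagents that add atoms: N,N-dimethylformamide, CN(C)C=O; water, O
Why: Vilsmeier–Haack formylation of the glycal at its nucleophilic enol ether carbon (future C9), a known reaction of benzyl-type protected glycals, brings in C8 as the aldehyde carbon.

Step 4
Reactants: 5 2-C-formyl-3,4-di-O-(2-naphthylmethyl)-L-arabinal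
Product: 6 methyl 2,3-dideoxy-2-C-formyl-4-O-(2-naphthylmethyl)-β-L-glycero-pent-2-enopyranoside
Conditions: NaOMe (0.2 equiv), MeOH/THF, 0 °C
Reagents that add atoms: methanol (as NaOMe/MeOH), CO
Why: Oxa-Michael addition of methoxide to C1 of the push–pull enal followed by E1cB loss of the allylic naphthylmethoxide at the future C5 (an SN2′-type, Ferrier-like transposition of 2-C-formyl glycals) moves the double bond to C9=C5; the new acetal centre is expected trans to the C4 ether, because methoxide enters axially anti to that ether and both groups can then sit pseudoaxial, as in the α-selective D-galacto series.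

Step 5
Reactants: 6 methyl 2,3-dideoxy-2-C-formyl-4-O-(2-naphthylmethyl)-β-L-glycero-pent-2-enopyranoside; 7 methyl vinyl ether
Product: 9 methyl 2,3-dideoxy-2-C-(1-hydroxy-2-methoxyprop-2-en-1-yl)-4-O-(2-naphthylmethyl)-β-L-glycero-pent-2-enopyranoside (C8 epimers), via 1-methoxyvinyllithium 8 (not isolated)
Conditions: 7, t-BuLi, THF, −78 → 0 °C; then 6, −78 °C; aq NH4Cl
Reagents that add atoms: none
Why: α-Lithiation of methyl vinyl ether and 1,2-addition of the hard vinyllithium to the enal give the bis-allylic carbinol, whose new centre (C8) forms as a mixture and is removed in step 6.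

Step 6
Reactants: 9 the dienyl carbinol
Product: 10 methyl 2,3-dideoxy-2-C-(2-methoxyacryloyl)-4-O-(2-naphthylmethyl)-β-L-glycero-pent-2-enopyranoside
Conditions: Dess–Martin periodinane, NaHCO3, CH2Cl2, 0 °C → rt
Reagents that add atoms: none
Why: Dess–Martin oxidation of a bis-allylic alcohol under buffered conditions, the usual way to 2-alkoxy divinyl ketones, leaves the acid-labile enol ether and acetal intact.

Step 7
Reactants: 10 the 2-methoxy dienone
Product: 11 1α,7-dimethoxy-4β-(2-naphthylmethoxy)-5βH,9βH-cyclopenta[c]pyran-6-en-8-one (cis-fused 2-methoxycyclopentenone)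
Conditions: Sc(OTf)3 (10 mol %), LiClO4 (1 equiv), ClCH2CH2Cl, 25 → 40 °C
Reagents that add atoms: none
Why: Sc(OTf)3 binds the C8 carbonyl (chelated by the C7 methoxy group), the 3-oxidopentadienyl cation closes by conrotatory 4π electrocyclisation between C5 and C6, the methoxy-stabilised oxyallyl cation loses H6, and the scandium enolate is protonated at C9. The closest known reaction is the Lewis-acid-catalysed Nazarov cyclisation of 2-alkoxy-1,4-pentadien-3-ones in which one alkene is part of a ring. The cyclopentenone is the only ring formed and it closes in the electrocyclic mode (thermal conrotation, formally a 5-endo closure onto the pyran double bond). C5 is set by torquoselectivity: in the half-chair of 10 the anomeric methoxy group and the C4 ether are pseudoaxial on opposite faces, so C6 reaches C5 on the face anti to the C4–O bond, which is also the axial, chair-like trajectory; C9 is set by protonation of the enolate on the convex face, which gives the only strain-free (cis) ring fusion and remains correctable by enolisation. The step needs this torquoselectivity, loss of H6 and not H5 (secured by the C7 methoxy group, which localises the charge at C7), and survival of the allylic acetal and ether, whose ionisation is disfavoured because either cation would sit next to the acylated, electron-poor carbon C9.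

Step 8
Reactants: 11 the cis-fused 2-methoxycyclopentenone
Product: 12 8α-hydroxy-8β-[(isopropoxydimethylsilyl)methyl] adduct (C6=C7 methyl enol ether retained)
Conditions: (iPrO)Me2SiCH2MgCl (from (chloromethyl)isopropoxydimethylsilane and Mg), CeCl3, THF, −78 → −40 °C; aq NH4Cl
Reagents that add atoms: (isopropoxydimethylsilyl)methylmagnesium chloride, CC(C)O[Si](C)(C)C[Mg]Cl
Why: 1,2-Addition of Tamao's hydroxymethyl-anion equivalent as its weakly basic organocerium form (which suppresses enolisation at C9) occurs on the convex β face of the cis-fused bicycle, away from the pyran ring, and places C10 β and O8 α.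

Step 9
Reactants: 12 the β-hydroxysilane
Product: 13 8α-hydroxy-8β-hydroxymethyl compound (diol)
Conditions: 30% H2O2, KF, KHCO3, THF/MeOH, rt
Reagents that add atoms: hydrogen peroxide, OO
Why: Tamao–Fleming oxidation converts the C–Si bond into C–OH with retention under weakly basic conditions that touch neither the enol ether nor the acetal.

Step 10
Reactants: 13 the diol
Product: 14 10-O-TIPS ether of 13
Conditions: TIPSCl, imidazole, DMAP (cat.), DMF, rt
Reagents that add atoms: triisopropylsilyl chloride, CC(C)[Si](Cl)(C(C)C)C(C)C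
Why: Selective silylation of the primary hydroxyl over the hindered tertiary one gives an acid-stable ether and removes the one hydroxyl that could direct the later C7 reduction to the wrong face.

Step 11
Reactants: 14 the methyl enol ether
Product: 15 8α-hydroxy-10-O-TIPS 7-ketone
Conditions: oxalic acid (0.1 M aq), THF, 0 °C → rt
Reagents that add atoms: water, O
Why: Mild acid hydrolysis of the methyl enol ether (C6 protonation, hydration at C7, loss of methanol) is far faster than hydrolysis of the glycosidic acetal or of the TIPS ether and unmasks the C7 ketone.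

Step 12
Reactants: 15 the α-hydroxy ketone
Product: 16 7β,8α-diol
Conditions: Me4NBH(OAc)3, MeCN/AcOH, −30 → −20 °C
Reagents that add atoms: none
Why: Saksena–Evans hydroxyl-directed reduction, in which the 8α-hydroxyl exchanges onto boron and hydride is transferred intramolecularly to the α face of C7, gives the 7β-alcohol trans to O8.

Step 13
Reactants: 17 p-coumaric acid
Product: 19 (E)-4-(triisopropylsilyloxy)cinnamic acid, via triisopropylsilyl ester 18 (not isolated)
Conditions: TIPSCl (2.2 equiv), imidazole, DMF, rt; then AcOH/THF/H2O, rt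
Reagents that add atoms: triisopropylsilyl chloride, CC(C)[Si](Cl)(C(C)C)C(C)C
Why: Bis-silylation followed by selective hydrolysis of the labile silyl ester leaves the aryl silyl ether and the E-alkene unchanged.

Step 14
Reactants: 16 the 7β,8α-diol; 19 (E)-4-(triisopropylsilyloxy)cinnamic acid
Product: 20 7β-O-[(E)-4-(triisopropylsilyloxy)cinnamoyl] ester of 16
Conditions: DCC, DMAP, CH2Cl2, 0 °C → rt
Reagents that add atoms: none
Why: Steglich esterification acylates the secondary 7-hydroxyl with retention and leaves the hindered tertiary 8-hydroxyl free.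

Step 15
Reactants: 20 the 7-O-cinnamoyl ester
Product: 21 8-O-TES ether of 20
Conditions: TESOTf (1.2 equiv), 2,6-lutidine, CH2Cl2, −78 °C
Reagents that add atoms: triethylsilyl triflate, CC[Si](CC)(CC)OS(=O)(=O)C(F)(F)F
Why: Silyl triflate silylation of the tertiary alcohol at low temperature masks the only free hydroxyl before the sulfonylation and Vilsmeier steps.

Step 16
Reactants: 21 the fully protected NAP ether
Product: 22 4β-alcohol
Conditions: DDQ, CH2Cl2/pH 7 phosphate buffer (10:1), 0 °C → rt
Reagents that add atoms: none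
Why: Oxidative cleavage of the 2-naphthylmethyl ether by DDQ (benzylic hydride abstraction, hydrolysis of the oxocarbenium ion) spares the cinnamate, the silyl ethers and the acetal.

Step 17
Reactants: 22 the 4β-alcohol
Product: 24 C3=C4 enol ether (1α-methoxy 3-ene), via C4 triflate 23 (not isolated)
Conditions: Tf2O, 2,6-lutidine, CH2Cl2, −40 °C; then DBU, −40 °C → rt
Reagents that add atoms: none
Why: Sulfonylation and amidine-base E2 elimination can only form C3=C4, because the 4β-triflate has an antiperiplanar hydrogen at C3 alone (H5 is cis to the leaving group), as in known eliminations of pyranoside sulfonates toward the carbon bearing the ring oxygen.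

Step 18
Reactants: 24 the C3=C4 enol ether
Product: 26 11-aldehyde (1α-methoxy 3-en-11-al), via iminium salt 25 (not isolated)
Conditions: POCl3, DMF, 0 °C → rt; then aq NaOAc, 0 °C
Reagents that add atoms: N,N-dimethylformamide, CN(C)C=O; water, O
Why: Vilsmeier–Haack formylation at the β-carbon (C4) of the 2-alkoxy-3,4-dihydro-2H-pyran enol ether, the same reaction type as step 3 and the usual way to acylate such enol ethers at C4, installs C11 as a vinylogous formate that withstands the coming acid step.

Step 19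
Reactants: 26 the 1α-methoxy 11-aldehyde
Product: 27 1-hydroxy 11-aldehyde (lactol; 8-hydroxyl free)
Conditions: 0.5 M aq HCl/THF (1:4), rt
Reagents that add atoms: water, O
Why: Acid hydrolysis cleaves the methyl acetal (a 2-deoxy-type glycoside) and the tertiary TES ether, while conjugation with the aldehyde protects the enol ether from hydration and the TIPS ethers resist dilute acid; the lactol is expected to settle in the 1β-hydroxy form.

Step 20
Reactants: 27 the lactol; 28 isovaleryl chloride
Product: 29 1β-O-isovaleroyl 11-aldehyde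
Conditions: pyridine, DMAP (0.1 equiv), CH2Cl2, −20 → 0 °C
Reagents that add atoms: none
Why: Acylation of the equilibrating lactol traps the 1β-hydroxyl, which lies on the convex face, trans to the C9–C8 bond and axial (anomeric effect), while the hindered tertiary 8-hydroxyl does not react.

Step 21
Reactants: 29 the 1β-O-isovaleroyl 11-aldehyde
Product: 30 bis-TIPS luzonoid A (11-alcohol)
Conditions: NaBH4, CeCl3·7H2O, MeOH/THF, −40 °C
Reagents that add atoms: none
Why: Luche reduction converts the vinylogous formate aldehyde into the allylic alcohol (as in the reduction of 2-C-formyl glycals) faster than it attacks the cinnamate, the acyl acetal or the silyl ethers.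

Step 22
Reactants: 30 bis-TIPS luzonoid A
Product: 31 luzonoid A
Conditions: TBAF/AcOH (1:1), THF, 0 °C → rt
Reagents that add atoms: none
Why: Fluoride desilylation cleaves the aryl and the primary TIPS ethers, and the acetic acid buffer keeps the medium near neutral so that the acyl acetal, the enol ether and the position of the cinnamate are preserved.

**Compound list**

1 | 3,4-di-O-acetyl-L-arabinal | CC(=O)O[C@@H]1C=COC[C@@H]1OC(C)=O | starting material
2 | L-arabinal | O[C@@H]1C=COC[C@@H]1O | intermediate
3 | 3,4-di-O-(2-naphthylmethyl)-L-arabinal | O(Cc3ccc4ccccc4c3)[C@@H]1C=COC[C@@H]1OCc5ccc6ccccc6c5 | intermediate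
4 | 2-C-(dimethyliminiomethyl)-3,4-di-O-(2-naphthylmethyl)-L-arabinal dichlorophosphate | O(Cc3ccc4ccccc4c3)[C@@H]1C(C=[N+](C)C)=COC[C@@H]1OCc5ccc6ccccc6c5.[O-]P(=O)(Cl)Cl | intermediate (not isolated)
5 | 2-C-formyl-3,4-di-O-(2-naphthylmethyl)-L-arabinal | O(Cc3ccc4ccccc4c3)[C@@H]1C(C=O)=COC[C@@H]1OCc5ccc6ccccc6c5 | intermediate
6 | methyl 2,3-dideoxy-2-C-formyl-4-O-(2-naphthylmethyl)-β-L-glycero-pent-2-enopyranoside (OMe trans to the C4 ether) | CO[C@H]1OC[C@H](OCc3ccc4ccccc4c3)C=C1C=O | intermediate
7 | methyl vinyl ether | COC=C | starting material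
8 | 1-methoxyvinyllithium | [Li]C(=C)OC | intermediate (not isolated)
9 | methyl 2,3-dideoxy-2-C-(1-hydroxy-2-methoxyprop-2-en-1-yl)-4-O-(2-naphthylmethyl)-β-L-glycero-pent-2-enopyranoside, C8 epimers | CO[C@H]1OC[C@H](OCc3ccc4ccccc4c3)C=C1C(O)C(OC)=C | intermediate
10 | methyl 2,3-dideoxy-2-C-(2-methoxyacryloyl)-4-O-(2-naphthylmethyl)-β-L-glycero-pent-2-enopyranoside | CO[C@H]1OC[C@H](OCc3ccc4ccccc4c3)C=C1C(=O)C(OC)=C | intermediate
11 | cis-fused 2-methoxycyclopentenone: 1α-OMe, 4β-ONAP, 5β-H, 9β-H, C6=C7(OMe), C8=O | CO[C@H]1OC[C@H](OCc3ccc4ccccc4c3)[C@H]2C=C(OC)C(=O)[C@@H]12 | intermediate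
12 | 8α-hydroxy-8β-[(isopropoxydimethylsilyl)methyl] adduct of 11 | CO[C@H]1OC[C@H](OCc3ccc4ccccc4c3)[C@H]2C=C(OC)[C@](O)(C[Si](C)(C)OC(C)C)[C@@H]12 | intermediate
13 | 8α-hydroxy-8β-hydroxymethyl enol ether (diol) | CO[C@H]1OC[C@H](OCc3ccc4ccccc4c3)[C@H]2C=C(OC)[C@](O)(CO)[C@@H]12 | intermediate
14 | 10-O-TIPS ether of 13 | CO[C@H]1OC[C@H](OCc3ccc4ccccc4c3)[C@H]2C=C(OC)[C@](O)(CO[Si](C(C)C)(C(C)C)C(C)C)[C@@H]12 | intermediate
15 | 8α-hydroxy-10-O-TIPS 7-ketone | CO[C@H]1OC[C@H](OCc3ccc4ccccc4c3)[C@H]2CC(=O)[C@](O)(CO[Si](C(C)C)(C(C)C)C(C)C)[C@@H]12 | intermediate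
16 | 7β,8α-diol | CO[C@H]1OC[C@H](OCc3ccc4ccccc4c3)[C@H]2C[C@H](O)[C@](O)(CO[Si](C(C)C)(C(C)C)C(C)C)[C@@H]12 | intermediate
17 | p-coumaric acid | OC(=O)/C=C/c1ccc(O)cc1 | starting material
18 | triisopropylsilyl (E)-4-(triisopropylsilyloxy)cinnamate | CC(C)[Si](C(C)C)(C(C)C)OC(=O)/C=C/c1ccc(O[Si](C(C)C)(C(C)C)C(C)C)cc1 | intermediate (not isolated)
19 | (E)-4-(triisopropylsilyloxy)cinnamic acid | OC(=O)/C=C/c1ccc(O[Si](C(C)C)(C(C)C)C(C)C)cc1 | intermediate
20 | 7β-O-[(E)-4-(triisopropylsilyloxy)cinnamoyl] ester of 16 | CO[C@H]1OC[C@H](OCc3ccc4ccccc4c3)[C@H]2C[C@H](OC(=O)/C=C/c5ccc(O[Si](C(C)C)(C(C)C)C(C)C)cc5)[C@](O)(CO[Si](C(C)C)(C(C)C)C(C)C)[C@@H]12 | intermediate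
21 | 8-O-TES ether of 20 | CO[C@H]1OC[C@H](OCc3ccc4ccccc4c3)[C@H]2C[C@H](OC(=O)/C=C/c5ccc(O[Si](C(C)C)(C(C)C)C(C)C)cc5)[C@](O[Si](CC)(CC)CC)(CO[Si](C(C)C)(C(C)C)C(C)C)[C@@H]12 | intermediate
22 | 4β-alcohol | CO[C@H]1OC[C@H](O)[C@H]2C[C@H](OC(=O)/C=C/c3ccc(O[Si](C(C)C)(C(C)C)C(C)C)cc3)[C@](O[Si](CC)(CC)CC)(CO[Si](C(C)C)(C(C)C)C(C)C)[C@@H]12 | intermediate
23 | 4β-triflate | CO[C@H]1OC[C@H](OS(=O)(=O)C(F)(F)F)[C@H]2C[C@H](OC(=O)/C=C/c3ccc(O[Si](C(C)C)(C(C)C)C(C)C)cc3)[C@](O[Si](CC)(CC)CC)(CO[Si](C(C)C)(C(C)C)C(C)C)[C@@H]12 | intermediate (not isolated)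
24 | C3=C4 enol ether (C4 unsubstituted) | CO[C@H]1OC=C[C@H]2C[C@H](OC(=O)/C=C/c3ccc(O[Si](C(C)C)(C(C)C)C(C)C)cc3)[C@](O[Si](CC)(CC)CC)(CO[Si](C(C)C)(C(C)C)C(C)C)[C@@H]12 | intermediate
25 | C4 (dimethyliminio)methyl enol ether dichlorophosphate | CO[C@H]1OC=C(C=[N+](C)C)[C@H]2C[C@H](OC(=O)/C=C/c3ccc(O[Si](C(C)C)(C(C)C)C(C)C)cc3)[C@](O[Si](CC)(CC)CC)(CO[Si](C(C)C)(C(C)C)C(C)C)[C@@H]12.[O-]P(=O)(Cl)Cl | intermediate (not isolated)
26 | 1α-methoxy 3-en-11-al (8-O-TES) | CO[C@H]1OC=C(C=O)[C@H]2C[C@H](OC(=O)/C=C/c3ccc(O[Si](C(C)C)(C(C)C)C(C)C)cc3)[C@](O[Si](CC)(CC)CC)(CO[Si](C(C)C)(C(C)C)C(C)C)[C@@H]12 | intermediate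
27 | 1-hydroxy 3-en-11-al, drawn as the 1β-lactol (equilibrating anomers), 8-OH free | O[C@@H]1OC=C(C=O)[C@H]2C[C@H](OC(=O)/C=C/c3ccc(O[Si](C(C)C)(C(C)C)C(C)C)cc3)[C@](O)(CO[Si](C(C)C)(C(C)C)C(C)C)[C@@H]12 | intermediate
28 | isovaleryl chloride | CC(C)CC(=O)Cl | starting material
29 | 1β-O-isovaleroyl 3-en-11-al | CC(C)CC(=O)O[C@@H]1OC=C(C=O)[C@H]2C[C@H](OC(=O)/C=C/c3ccc(O[Si](C(C)C)(C(C)C)C(C)C)cc3)[C@](O)(CO[Si](C(C)C)(C(C)C)C(C)C)[C@@H]12 | intermediate
30 | bis-TIPS luzonoid A | CC(C)CC(=O)O[C@@H]1OC=C(CO)[C@H]2C[C@H](OC(=O)/C=C/c3ccc(O[Si](C(C)C)(C(C)C)C(C)C)cc3)[C@](O)(CO[Si](C(C)C)(C(C)C)C(C)C)[C@@H]12 | intermediate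
31 | luzonoid A | CC(C)CC(=O)O[C@@H]1OC=C(CO)[C@H]2C[C@H](OC(=O)/C=C/c3ccc(O)cc3)[C@](O)(CO)[C@@H]12 | target

**Step count and risks**

Total: 22 steps. Longest linear sequence: 21 steps (steps 1–12 and 14–22, from 1); step 13 is a one-step branch.

Steps most likely to fail:

1. Step 7. The Lewis acid may ionise the anomeric methoxy group or trigger its β-elimination from the scandium enolate, or the torquoselectivity may be low if the diaxial half-chair is not dominant. Fallback, a stepwise polar annulation that sets out from 6 and returns at 11: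
   - CH2=CHMgBr/CuBr·SMe2 (THF, −78 °C, cold AcOH quench) adds to C5 anti to the C4 ether to give the vinyl aldehyde F1.
   - MeOCH2Li (from Bu3SnCH2OMe and n-BuLi) adds to the aldehyde to give the carbinol F2.
   - Dess–Martin oxidation gives the methoxymethyl ketone F3.
   - OsO4 (cat.)/NaIO4 with 2,6-lutidine cleaves the vinyl group to the keto aldehyde F4.
   - Intramolecular aldol condensation with piperidinium acetate (C7 enolate onto the C6 aldehyde, dehydration, equilibration of C9 to the cis fusion) closes the ring to 11.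

2. Step 12. Ligand exchange at the hindered tertiary 8-hydroxyl may be too slow, so that hydride is delivered externally on the convex face and the wrong C7 epimer forms. Fallback, which sets out from 15 and returns at 20: NaBH4 (MeOH, −20 °C) is used deliberately for convex-face reduction to the cis-diol F5, and Mitsunobu esterification with acid 19 (PPh3, DIAD, toluene) then inverts C7 and gives the 7β-cinnamate 20 directly.

3. Step 17. The triflate may undergo substitution or ring-oxygen participation in place of anti-elimination, or eliminate slowly because the conformer with an axial C4–O bond is disfavoured. Fallback, which sets out from 22 and returns at 26: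
   - Dess–Martin oxidation gives the 4-ketone F6.
   - Kinetic enolisation toward the C3 methylene (KN(SiMe3)2, PhNTf2, THF, −78 °C) gives the enol triflate F7.
   - Formylation with Pd(PPh3)4, CO (1 atm) and Bu3SnH (slow addition, THF, 50 °C) gives aldehyde 26.

Further compounds
F1 | step 7 | methyl 2,3-dideoxy-2-C-formyl-4-O-(2-naphthylmethyl)-3-C-vinyl-pentopyranoside (vinyl trans to the C4 ether, C9 epimers) | CO[C@H]1OC[C@H](OCc3ccc4ccccc4c3)[C@@H](C=C)C1C=O
F2 | step 7 | 2-C-(1-hydroxy-2-methoxyethyl) carbinol derived from F1 | CO[C@H]1OC[C@H](OCc3ccc4ccccc4c3)[C@@H](C=C)C1C(O)COC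
F3 | step 7 | 2-C-(methoxyacetyl) ketone derived from F2 | CO[C@H]1OC[C@H](OCc3ccc4ccccc4c3)[C@@H](C=C)C1C(=O)COC
F4 | step 7 | 3-C-formyl-2-C-(methoxyacetyl) keto aldehyde | CO[C@H]1OC[C@H](OCc3ccc4ccccc4c3)[C@@H](C=O)C1C(=O)COC
F5 | step 12 | 7α,8α-diol (C7 epimer of 16) | CO[C@H]1OC[C@H](OCc3ccc4ccccc4c3)[C@H]2C[C@@H](O)[C@](O)(CO[Si](C(C)C)(C(C)C)C(C)C)[C@@H]12
F6 | step 17 | 4-ketone derived from 22 | CO[C@H]1OCC(=O)[C@H]2C[C@H](OC(=O)/C=C/c3ccc(O[Si](C(C)C)(C(C)C)C(C)C)cc3)[C@](O[Si](CC)(CC)CC)(CO[Si](C(C)C)(C(C)C)C(C)C)[C@@H]12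
F7 | step 17 | C3=C4 enol triflate | CO[C@H]1OC=C(OS(=O)(=O)C(F)(F)F)[C@H]2C[C@H](OC(=O)/C=C/c3ccc(O[Si](C(C)C)(C(C)C)C(C)C)cc3)[C@](O[Si](CC)(CC)CC)(CO[Si](C(C)C)(C(C)C)C(C)C)[C@@H]12
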